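Remark on the chemistry: the target is taken exactly as drawn, which puts C3 (on C4) and C20 (on C6) on opposite faces of the oxolane. Locants C1 to O35 follow the atom order of the target SMILES, and every stereocentre of an intermediate has the spatial arrangement it has in 37 unless stated.

## Analysis of the target

Compound 37 is a tetracyclic diterpenoid ester. An oxolane (C4, O5, C6, C7, C14) is cis-fused at C7–C14 to a cyclohexane (C7 to C11, C14). A seven-membered lactone (C6, C7, C8, C15, C17, O19, C20) and a nine-membered oxonane (C2, C3, C4, O5, C6, C20, C22, C33, C34) both share atoms with the oxolane, the oxonane sharing the C4–O5–C6 unit. There are ten stereocentres: C4 (S), C6 (R), C7 (S), C8 (R), C11 (R), C14 (R), C15 (R), C20 (S), C22 (R) and C34 (S). H6, H7 and H14 lie on one face of the oxolane and H4 on the other, so the lactone and the cyclohexane are cis on the oxolane, whereas the C3 arm is trans to C20 across O5. On the cyclohexane the C15 side chain on C8 is trans to C6 on C7, the C11 hydroxyl is cis to C4, and O23 and O35 are 1,3-syn. Sensitive points are the epimerisable C15 next to the lactone carbonyl, the tertiary ester oxygen on C20, the allylic alcohol beside the exocyclic methylene, and the octanoate that sits 1,3 to a free hydroxyl and can migrate. The synthesis is hard because the medium ring is bridged trans across the oxolane, because the quaternary, oxygenated C20 is flanked by the oxygenated C6 and C22, and because three hydroxyl groups must be told apart. The strategy rests on one feature: O23 on C22 and O35 on C34 are 1,3-related through C33, and C34 is bonded to C2, which carries the C1 methylene. This is a masked β-hydroxy enone, that is an isoxazoline C34=N–O23–C22 with C33 as its methylene carbon.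

## Retrosynthetic reasoning

Target 37 is traced back to enone 36 by changing the C34 carbinol into a ketone. The reduction is left to the end because the α-methylene ketone can be reduced 1,2 under catalyst control. Ester 36 comes from β-hydroxy enone 34 and octanoyl chloride 35; at that stage C22 carries the only secondary hydroxyl, so no selection between two carbinols is needed. Enone 34 is the N–O cleavage product of isoxazoline 32.

In 32 the bonds C33–C34 and O23–C22 are cut together, which leads to oxime 29, the precursor of a nitrile oxide on C34 and a vinyl group on C20. The cut is made here because one cycloaddition then forms two skeletal bonds, closes the oxonane and the heterocycle, places both oxygens and leaves C1=C2 intact. All earlier work is then done on a tricycle without a medium ring. The forward reaction has to close a strained nine-membered ring faster than the dipole dimerises, with oxygen on C22 and from the correct face of the vinyl group.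

Oxime 29 is taken back through enal 28 and alcohol 27 to acetate 26, and there the C3–C4 bond is cut. This gives the methyl acetal 24 and the allylsilane 25. The cut is chosen because an oxocarbenium ion at C4 is attacked opposite to C11 and C20, which is the trans arrangement across O5 that the target needs. Reagent 25 also brings C1, C2, C3 and C34 at once in the right oxidation pattern.

Acetal 24 is opened at O5–C4 to aldehyde 23, which comes from the silyl ether 22. The lactone is already closed in 22, so O19 cannot compete with O5 for C4 when the acetal forms.

Lactone 22 is cut at C17–O19 to hydroxy acid 20, and this is taken back by oxidation level and protecting-group changes through 18 and 17 to triol 16. Doing this before C4 is oxidised requires the two primary oxygens, on C4 and C17, to carry different groups.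

In 16 the C11 hydroxyl is traced to the C10–C11 epoxide of 15, opened by hydride at C10. The vinyl carbinol at C20 is traced to the terminal epoxide of 14 by removing C33, a one-carbon homologation in the forward sense. Both tertiary alcohols thus come from epoxides whose configuration is set by a neighbouring hydroxyl.

The ring epoxide of 14 is placed by the C4 hydroxyl of 13. Alcohol 13 is traced to diene 11 by removing water across C4–C14; forward, a borane adds hydrogen to C14 away from the C7 side chain.

Diene 11 is traced through diol 10 to β-hydroxysilane 8 and ketone 7, cutting C4–C14. C4 is added as a silylmethyl group and the alkene is unveiled only after the isopropenyl group has been hydroborated, so that the two primary alcohols (C17, then C4) appear one after the other and C15 is set next to the bulky C7.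

Ketone 7 comes from epoxy alcohol 6 and this from allylic alcohol 5, where the free C6 hydroxyl directs the epoxidation that fixes C20. Cutting C6–C7 of 5 gives (R)-carvone 1 and methacrolein 2. Carvone supplies C8 with the correct configuration, the C12 methyl, and the isopropenyl group that becomes C15 to C17.

## Alternatives that were turned down

Alternative 1: The oxolane is taken apart at O5–C6, C6–C7 and C4–C14 into three pieces: the diazoketone A2 (C6 and C20 to C34), 3-bromobut-3-enal A3 (C1 to C4) and the cyclohexenone A4 (C7 to C14 with the C15 to C17 side chain). In the forward step Rh2(OAc)4 turns A2 into a rhodium carbenoid, the carbonyl oxygen of A3 captures it, and the resulting carbonyl ylide adds across C7=C14 of A4 on the face away from the C8 substituent, giving the bicyclic ketone A1.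
- For it: it is the most convergent plan. Three bonds, the oxolane and four stereocentres (C4, C6, C7, C14) arise in one step, the cis ring fusion comes for free, and the C11 ketone of A1 would accept a methyl nucleophile from the convex face. On step economy it is stronger than the chosen route.
- Against it: the ylide has several other outlets (a dioxolane with a second aldehyde, cyclopropanation, insertion), and A3 is a β,γ-unsaturated aldehyde that isomerises easily. Regio- and endo/exo-selectivity toward an unsymmetrical enone are open. Above all, the target needs C3 and C20 trans across O5, which requires the ylide to react in the geometry that is usually the minor one. C20 and C22 would still have to be set afterwards.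
- In comparison: the chosen route is linear and longer, but it sets each oxolane centre singly by a substrate-controlled reaction with a known model, and the trans C4/C6 pattern comes from a simple convex-face allylation.

Alternative 2: The C6–C20 bond inside the lactone is cut. The substrate is the C6 acetate A6, whose C17 carboxyl is esterified with the Z trimethylsilyl enol ether of 3-hydroxybutan-2-one. Me3SiOTf ionises the acetate to the oxocarbenium ion, the enol ether attacks it through C20, and the tricyclic lactone A5 results with a methyl ketone at C22.
- For it: the quaternary C20 and the seven-membered lactone form together, and the tether guarantees that C20 and C8 are cis on the oxolane. No tertiary alcohol has to be acylated. On this point it is stronger than the chosen route, where the lactonisation of step 14 is a weak step.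
- Against it: the C20 configuration depends on the geometry of a tetrasubstituted enol ether that is hard to make pure and on a seven-membered cyclic transition state that cannot be predicted. The product A5 carries C22 as a ketone and C33 as a methyl group, so the C22 oxygen stereocentre, the C33–C34 bond and the medium ring need a separate endgame with the oxygen pattern reversed.
- In comparison: the chosen route takes both oxygens of the C22/C34 pair and the ring closure from one cycloaddition, and sets C20 by a directed epoxidation with a well-established stereochemical preference.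

Alternative 3: The cyclohexane is cut at C11–C14. The substrate is the acylated dihydrofuran A8, an enone C8(=O)–C7=C14 carrying a 4-oxopentanoyl chain. SmI2 in THF and methanol reduces the methyl ketone to a ketyl at C11, which adds to C14; protonation of the samarium enolate at C7 gives the cis-fused A7 with the C11 tertiary alcohol.
- For it: the carbocycle and C11 form in one step on an oxolane that already holds C4, C6, C20 and C22, the last two as an acetonide. C22 is therefore fixed before any ring closure, which is stronger than the chosen route, where C22 is set in the risky step.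
- Against it: the samarium enolate at C7 has the ring oxygen on C6 in the β position, so opening of the oxolane by β-elimination competes. The orientation of the C11 hydroxyl relative to C14 is not secured. C8 ends as a ketone, so C8, C15 and the whole propionate unit must be added and lactonised afterwards, and the oxolane with its quaternary C20 must be built from scratch beforehand.
- In comparison: the chosen route takes C8 and the C15 to C17 carbons from carvone and needs no carbon–carbon bond formation on the cyclohexane.

Key step: step 21

Step 1
Reactants: 1 (R)-carvone; 2 methacrolein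
Product: 5 syn-aldol adduct (carvone with a 1-hydroxy-2-methylprop-2-enyl group on C7 trans to the isopropenyl group), via lithium dienolate 3 (not isolated), via titanium enolate 4 (not isolated)
Conditions: LDA, THF, −78 °C; ClTi(OiPr)3, −78 → −40 °C; 2, −78 °C; aq NH4Cl
Reagents that add atoms: none
Why: Directed aldol addition: kinetic deprotonation at C7 and transmetalation give a triisopropoxytitanium enolate, a class whose additions to aldehydes are syn-selective even for the E enolates of cyclic ketones, so the C6 carbinol should form syn to the C7–C8 bond. The aldehyde approaches C7 opposite to the isopropenyl group on C8, which sets the trans C7/C8 relationship.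

Step 2
Reactants: 5 syn-aldol adduct
Product: 6 erythro epoxy alcohol (2-methyloxiran-2-yl group on C6)
Conditions: VO(acac)2 (cat.), t-BuOOH, CH2Cl2, 0 °C → rt
Reagents that add atoms: tert-butyl hydroperoxide, CC(C)(C)OO
Why: Hydroxyl-directed vanadium-catalysed epoxidation reacts only at the allylic C20=C22 alkene. For allylic alcohols substituted on the proximal alkene carbon, strain between that substituent (C21) and the carbinol substituent (C7) in the vanadate ester strongly favours the erythro epoxide, which places the future O19 correctly on C20.

Step 3
Reactants: 6 erythro epoxy alcohol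
Product: 7 triethylsilyl ether at O5
Conditions: Et3SiCl, imidazole, DMAP (cat.), DMF, rt
Reagents that add atoms: chlorotriethylsilane, CC[Si](CC)(CC)Cl
Why: Silylation of the secondary alcohol under mildly basic conditions that a β-hydroxy ketone and an epoxide tolerate; it blocks retro-aldol cleavage in the basic steps that follow.

Step 4
Reactants: 7 triethylsilyl ether
Product: 8 β-hydroxysilane (tertiary C14 alcohol carrying CH2SiMe3; C14 configuration immaterial)
Conditions: Me3SiCH2MgCl, CeCl3, THF, −78 → −20 °C
Reagents that add atoms: (trimethylsilyl)methylmagnesium chloride, C[Si](C)(C)C[Mg]Cl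
Why: 1,2-Addition of the weakly basic organocerium reagent to the hindered, enolisable enone carbonyl (first half of a Peterson olefination); the added carbon becomes C4. Keeping C14 sp3 at this stage leaves the isopropenyl group as the only alkene that 9-BBN can attack in step 5.

Step 5
Reactants: 8 β-hydroxysilane
Product: 10 diol (primary C17 alcohol; C15 as in the target), via B-alkyl-9-BBN adduct 9 (not isolated)
Conditions: 9-BBN, THF, 0 °C → rt; then 30% H2O2, aq NaOH, 0 °C
Reagents that add atoms: hydrogen peroxide, OO
Why: Hydroboration–oxidation of the only 1,1-disubstituted alkene. In the conformer with H8 eclipsing the C15=C17 bond (least allylic strain) the borane comes from the C9 side, away from the heavily substituted C7, which should give the 15R configuration.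

Step 6
Reactants: 10 diol
Product: 11 diene (exocyclic C14=C4 methylene conjugated to C10=C11; C17 4-methoxybenzyl ether)
Conditions: KH, THF, 0 °C → rt; then 4-MeOC6H4CH2Cl, Bu4NI, rt
Reagents that add atoms: 4-methoxybenzyl chloride, COc1ccc(CCl)cc1
Why: Peterson olefination: the potassium alkoxide of the β-hydroxysilane loses Me3SiOK by syn-elimination to give the exocyclic alkene. The primary alkoxide is then alkylated in the same flask (Williamson ether synthesis).

Step 7
Reactants: 11 diene
Product: 13 homoallylic alcohol (C4 hydroxymethyl on C14 cis to the C6 side chain), via B-alkyl-9-BBN adduct 12 (not isolated)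
Conditions: 9-BBN (excess), THF, rt → 45 °C; then 30% H2O2, aq NaOH, 0 °C
Reagents that add atoms: hydrogen peroxide, OO
Why: Hydroboration–oxidation at the terminus of the 1,3-diene: boron adds to C4 and hydrogen to C14 from the face opposite the branched substituent on the neighbouring C7, the same preference that makes 2-substituted methylenecyclohexanes give cis products with 9-BBN. The trisubstituted C10=C11 alkene does not react under these conditions.

Step 8
Reactants: 13 homoallylic alcohol
Product: 14 bis-epoxide (C10–C11 epoxide on the face of the C4 hydroxymethyl group)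
Conditions: VO(acac)2 (cat.), t-BuOOH, CH2Cl2, rt
Reagents that add atoms: tert-butyl hydroperoxide, CC(C)(C)OO
Why: Hydroxyl-directed vanadium-catalysed epoxidation of a homoallylic alcohol: the C4 alkoxide on vanadium delivers oxygen to C10=C11 on its own face, which puts the C11 oxygen cis to C4.

Step 9
Reactants: 14 bis-epoxide
Product: 15 vinyl carbinol (C20 tertiary alcohol with methyl and vinyl groups)
Conditions: Me3S+ I−, n-BuLi, THF, −10 °C → rt
Reagents that add atoms: trimethylsulfonium iodide, C[S+](C)C.[I-]
Why: One-carbon homologation of an epoxide to an allylic alcohol with dimethylsulfonium methylide: the ylide opens the terminal epoxide at the CH2 carbon C22 and the sulfonium betaine eliminates dimethyl sulfide under the excess base, so C20 is not touched. The trisubstituted ring epoxide is far less reactive toward this nucleophile.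

Step 10
Reactants: 15 vinyl carbinol
Product: 16 triol (C11 tertiary alcohol; C10 methylene)
Conditions: LiEt3BH, THF, 0 °C → rt
Reagents that add atoms: none
Why: Hydride opening of a trisubstituted epoxide takes place by SN2 attack at the less substituted C10 and leaves the oxygen on C11 on the face fixed in step 8.

Step 11
Reactants: 16 triol
Product: 17 bis(triethylsilyl) ether (at O5 and at the C4 oxygen)
Conditions: Et3SiCl, imidazole, CH2Cl2, 0 °C
Reagents that add atoms: chlorotriethylsilane, CC[Si](CC)(CC)Cl
Why: Selective silylation of the only primary hydroxyl; the two tertiary alcohols do not react under these conditions.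

Step 12
Reactants: 17 bis(triethylsilyl) ether
Product: 18 primary alcohol (C17 hydroxyl free)
Conditions: DDQ, CH2Cl2–pH 7 buffer, 0 °C → rt
Reagents that add atoms: none
Why: Oxidative cleavage of the 4-methoxybenzyl ether (hydride abstraction to the benzylic oxocarbenium ion, then hydrolysis); silyl ethers, the vinyl group and the tertiary alcohols are stable in the buffered medium.

Step 13
Reactants: 18 primary alcohol
Product: 20 hydroxy acid (C17 carboxylic acid), via C17 aldehyde 19 (not isolated)
Conditions: TEMPO (cat.), NaClO2, NaOCl (cat.), MeCN–phosphate buffer (pH 6.7), 35 °C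
Reagents that add atoms: sodium chlorite, [Na+].[O-]Cl=O
Why: TEMPO-catalysed oxidation with chlorite as terminal oxidant takes the primary alcohol through the aldehyde to the acid near neutral pH, where the α-stereocentre C15 and the silyl ethers should survive.

Step 14
Reactants: 20 hydroxy acid
Product: 22 seven-membered lactone (O19–C17), via mixed anhydride 21 (not isolated)
Conditions: 2,4,6-Cl3C6H2COCl, Et3N, THF, rt; then DMAP, toluene, 90 °C, high dilution
Reagents that add atoms: none
Why: Yamaguchi lactonisation: DMAP converts the mixed anhydride into an acylpyridinium ion, which is captured by the C20 hydroxyl. This is the only hydroxyl that can reach C17, because the C11 hydroxyl is trans to the side chain across the ring; the tertiary alcohol is a poor nucleophile, hence heat and dilution.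

Step 15
Reactants: 22 seven-membered lactone
Product: 23 C4 aldehyde
Conditions: (COCl)2, DMSO, CH2Cl2, −78 → −40 °C; then Et3N, → 0 °C
Reagents that add atoms: none
Why: Swern conditions convert a primary triethylsilyl ether directly into the aldehyde: the activated sulfonium species cleaves the unhindered Si–O bond and oxidises the alkoxide. The hindered secondary silyl ether on O5 is left, which saves a deprotection step.

Step 16
Reactants: 23 C4 aldehyde
Product: 24 tricyclic methyl acetal (2-methoxyoxolane; both C4 anomers)
Conditions: PPTS, MeOH, HC(OMe)3, rt → 40 °C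
Reagents that add atoms: methanol, CO
Why: Acid-catalysed methanolysis removes the silyl group from O5, the freed hydroxyl adds to the C4 aldehyde and the lactol is converted into the methyl acetal. With O19 already acylated, O5 is the only oxygen that can close a ring onto C4.

Step 17
Reactants: 24 tricyclic methyl acetal; 25 2-[(trimethylsilyl)methyl]allyl acetate
Product: 26 allylic acetate (C4 arm trans to C20 across the oxolane)
Conditions: BF3·OEt2, CH2Cl2, −78 → −30 °C
Reagents that add atoms: none
Why: Hosomi–Sakurai allylation of the oxolane oxocarbenium ion: the allylsilane attacks C4 opposite to both C11 (on C14) and C20 (on C6). This is also the inside face of the envelope that keeps the C7 substituent pseudo-equatorial, so the arm is installed trans to C20 as 4S requires.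

Step 18
Reactants: 26 allylic acetate
Product: 27 allylic alcohol
Conditions: K2CO3 (cat.), MeOH, 0 °C
Reagents that add atoms: none
Why: Base-catalysed transesterification of the primary allylic acetate; the lactone, with a tertiary alkoxy group and an α-branch, is far more hindered and should survive short exposure at 0 °C.

Step 19
Reactants: 27 allylic alcohol
Product: 28 enal (2-methylenepropanal arm)
Conditions: MnO2, CH2Cl2, rt
Reagents that add atoms: none
Why: MnO2 oxidises allylic alcohols selectively to the enal; the tertiary alcohol is inert.

Step 20
Reactants: 28 enal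
Product: 29 oxime (E)
Conditions: NH2OH·HCl, NaOAc, EtOH, 0 °C → rt
Reagents that add atoms: hydroxylamine hydrochloride, [NH3+]O.[Cl-]
Why: Condensation of the aldehyde with hydroxylamine in buffered ethanol; for a 2-substituted acrolein, addition to the carbonyl and loss of water should be faster than conjugate addition. The E isomer is expected to dominate and both isomers converge in step 21.

Step 21
Reactants: 29 oxime
Product: 32 pentacyclic isoxazoline, via hydroximoyl chloride 30 (not isolated), via nitrile oxide 31 (not isolated)
Conditions: aq NaOCl, CH2Cl2, 0 °C → rt, slow addition of 29 (final concentration about 1 mM)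
Reagents that add atoms: none
Why: Hypochlorite chlorinates the aldoxime to the hydroximoyl chloride, which loses HCl to the conjugated nitrile oxide; this adds to the C22=C33 vinyl group in a concerted suprafacial [3+2] cycloaddition, the bridged mode of the intramolecular nitrile oxide–alkene cycloaddition known for rings of nine members and more. The oxonane closes through the new C33–C34 bond in the endo sense (both alkene carbons become ring members) and the isoxazoline closes in the same event through O23–C22, so that C34=N sits at a bridgehead of a bicyclo[6.2.1] unit, a size at which such a bridgehead double bond is tolerated. The regiochemistry, oxygen to the substituted C22 and carbon to the terminal C33, is the electronic preference of monosubstituted alkenes and is reinforced because the other mode would force the dipole carbon onto the neopentyl C22 beside quaternary C20. The only new stereocentre, C22, is controlled by the neighbouring C20 and by the tether: with the C21 methyl anti to the incoming dipole, the lactone oxygen O19 inside (the usual preference of allylic oxygen in nitrile oxide additions) and C6 outside, oxygen is delivered to the face that gives 22R. The competing arrangement with C6 inside would give the epimer, so this preference has to be checked in the first experiment. The step needs ring closure to outrun furoxan formation, which slow addition at high dilution secures, and the dipole's own 1,1-disubstituted alkene is a poor dipolarophile. The arm on C4 and the vinyl group on C20 lie on opposite faces of the oxolane and must meet around O5, which makes the ring more strained than a cis-bridged one and is the main risk of the route.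

Step 22
Reactants: 32 pentacyclic isoxazoline
Product: 34 β-hydroxy enone (C22 hydroxyl; C34 ketone conjugated to C2=C1), via β-hydroxy imine 33 (not isolated)
Conditions: Mo(CO)6, B(OH)3, MeCN–H2O, 80 °C
Reagents that add atoms: water, O
Why: Mo(CO)6 cleaves the N–O bond of isoxazolines reductively in wet acetonitrile and the β-hydroxy imine is hydrolysed to the ketone. Boric acid buffers the ammonia that is set free so that it does not add to the α-methylene ketone; the alkenes and the lactone are untouched.

Step 23
Reactants: 34 β-hydroxy enone; 35 octanoyl chloride
Product: 36 C22 octanoate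
Conditions: pyridine, DMAP (cat.), CH2Cl2, 0 °C
Reagents that add atoms: none
Why: Acylation of the only secondary hydroxyl under weakly basic conditions, chosen to avoid β-elimination of the β-acyloxy ketone; the tertiary C11 hydroxyl does not react.

Step 24
Reactants: 36 C22 octanoate
Product: 37 target CNP0295349.4
Conditions: (R)-2-methyl-CBS-oxazaborolidine, catecholborane, toluene, −78 °C
Reagents that add atoms: none
Why: Corey–Bakshi–Shibata reduction: the (R)-oxazaborolidine binds the ketone with the α-branched alkenyl carbon C2 as the large group and the C33 methylene as the small one, and delivers hydride to the face that gives the 34S alcohol, 1,3-syn to the octanoate. Catecholborane at −78 °C reduces 1,2 and leaves the lactone and the ester alone.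

Compound list

1 | (R)-carvone | CC1=CC[C@H](CC1=O)C(C)=C | starting material
2 | methacrolein (2-methylprop-2-enal) | CC(=C)C=O | starting material
3 | lithium dienolate of 1, deprotonated at C7 (not isolated) | [Li]OC1=C[C@@H](CC=C1C)C(C)=C | intermediate
4 | triisopropoxytitanium enolate of 1 (not isolated) | CC(C)O[Ti](OC(C)C)(OC(C)C)OC1=C[C@@H](CC=C1C)C(C)=C | intermediate
5 | syn-aldol adduct: carvone with a 1-hydroxy-2-methylprop-2-enyl group on C7, trans to the isopropenyl group, carbinol C6 syn to the C7–C8 bond | O[C@@H](C(C)=C)[C@H]1[C@@H](CC=C(C)C1=O)C(C)=C | intermediate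
6 | erythro epoxy alcohol: 5 with C20=C22 epoxidised, epoxide oxygen erythro to the C6 hydroxyl | O[C@@H]([C@]2(C)CO2)[C@H]1[C@@H](CC=C(C)C1=O)C(C)=C | intermediate
7 | triethylsilyl ether of 6 at O5 | CC[Si](CC)(CC)O[C@@H]([C@]2(C)CO2)[C@H]1[C@@H](CC=C(C)C1=O)C(C)=C | intermediate
8 | β-hydroxysilane: 7 with Me3SiCH2 added to the C14 carbonyl (C14 configuration not defined) | CC[Si](CC)(CC)O[C@@H]([C@]2(C)CO2)[C@H]1[C@@H](CC=C(C)C1(O)C[Si](C)(C)C)C(C)=C | intermediate
9 | B-alkyl-9-BBN adduct of 8, boron on C17 (not isolated) | CC[Si](CC)(CC)O[C@@H]([C@]2(C)CO2)[C@H]1[C@@H](CC=C(C)C1(O)C[Si](C)(C)C)[C@@H](C)CB3C4CCCC3CCC4 | intermediate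
10 | diol: 8 with the isopropenyl group converted into a 1-hydroxypropan-2-yl group, C15 R | CC[Si](CC)(CC)O[C@@H]([C@]2(C)CO2)[C@H]1[C@@H](CC=C(C)C1(O)C[Si](C)(C)C)[C@@H](C)CO | intermediate
11 | diene: exocyclic C14=C4 methylene conjugated to C10=C11, C17 oxygen as 4-methoxybenzyl ether | CC[Si](CC)(CC)O[C@@H]([C@]2(C)CO2)[C@H]1[C@@H](CC=C(C)C1=C)[C@@H](C)COCc3ccc(OC)cc3 | intermediate
12 | B-alkyl-9-BBN adduct of 11, boron on C4 (not isolated) | CC[Si](CC)(CC)O[C@@H]([C@]2(C)CO2)[C@H]1[C@@H](CC=C(C)[C@H]1CB3C4CCCC3CCC4)[C@@H](C)COCc5ccc(OC)cc5 | intermediate
13 | homoallylic alcohol: C4 hydroxymethyl on C14, cis to the C6 side chain on C7 | CC[Si](CC)(CC)O[C@@H]([C@]2(C)CO2)[C@H]1[C@@H](CC=C(C)[C@H]1CO)[C@@H](C)COCc3ccc(OC)cc3 | intermediate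
14 | bis-epoxide: 13 with the C10–C11 epoxide on the face of the C4 hydroxymethyl group | CC[Si](CC)(CC)O[C@@H]([C@]2(C)CO2)[C@H]1[C@@H](C[C@H]3O[C@@]3(C)[C@H]1CO)[C@@H](C)COCc4ccc(OC)cc4 | intermediate
15 | vinyl carbinol: C20 tertiary alcohol with methyl and vinyl, ring epoxide retained | CC[Si](CC)(CC)O[C@@H]([C@@](C)(O)C=C)[C@H]1[C@@H](C[C@H]2O[C@@]2(C)[C@H]1CO)[C@@H](C)COCc3ccc(OC)cc3 | intermediate
16 | triol: C4 primary, C11 and C20 tertiary hydroxyls | CC[Si](CC)(CC)O[C@@H]([C@@](C)(O)C=C)[C@H]1[C@@H](CC[C@@](C)(O)[C@H]1CO)[C@@H](C)COCc2ccc(OC)cc2 | intermediate
17 | bis(triethylsilyl) ether: 16 silylated at the C4 oxygen | CC[Si](CC)(CC)O[C@@H]([C@@](C)(O)C=C)[C@H]1[C@@H](CC[C@@](C)(O)[C@H]1CO[Si](CC)(CC)CC)[C@@H](C)COCc2ccc(OC)cc2 | intermediate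
18 | primary alcohol: 17 without the 4-methoxybenzyl group | CC[Si](CC)(CC)O[C@@H]([C@@](C)(O)C=C)[C@H]1[C@@H](CC[C@@](C)(O)[C@H]1CO[Si](CC)(CC)CC)[C@@H](C)CO | intermediate
19 | C17 aldehyde (not isolated) | CC[Si](CC)(CC)O[C@@H]([C@@](C)(O)C=C)[C@H]1[C@@H](CC[C@@](C)(O)[C@H]1CO[Si](CC)(CC)CC)[C@@H](C)C=O | intermediate
20 | hydroxy acid: C17 carboxylic acid, free C20 and C11 hydroxyls | CC[Si](CC)(CC)O[C@@H]([C@@](C)(O)C=C)[C@H]1[C@@H](CC[C@@](C)(O)[C@H]1CO[Si](CC)(CC)CC)[C@@H](C)C(=O)O | intermediate
21 | mixed anhydride of 20 with 2,4,6-trichlorobenzoic acid (not isolated) | CC[Si](CC)(CC)O[C@@H]([C@@](C)(O)C=C)[C@H]1[C@@H](CC[C@@](C)(O)[C@H]1CO[Si](CC)(CC)CC)[C@@H](C)C(=O)OC(=O)c2c(Cl)cc(Cl)cc2Cl | intermediate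
22 | seven-membered lactone: O19–C17 closed, silyl ethers at O5 and at the C4 oxygen | CC[Si](CC)(CC)O[C@@H]1[C@H]2[C@@H](CC[C@@](C)(O)[C@H]2CO[Si](CC)(CC)CC)[C@@H](C)C(=O)O[C@@]1(C)C=C | intermediate
23 | C4 aldehyde of the lactone, O5 still silylated | CC[Si](CC)(CC)O[C@@H]1[C@H]2[C@@H](CC[C@@](C)(O)[C@H]2C=O)[C@@H](C)C(=O)O[C@@]1(C)C=C | intermediate
24 | tricyclic methyl acetal: oxolane closed, methoxy group on C4, both anomers | COC2O[C@@H]3[C@H]4[C@@H](CC[C@@](C)(O)[C@H]42)[C@@H](C)C(=O)O[C@@]3(C)C=C | intermediate
25 | 2-[(trimethylsilyl)methyl]allyl acetate | CC(=O)OCC(=C)C[Si](C)(C)C | starting material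
26 | allylic acetate: 2-(acetoxymethyl)allyl arm on C4, trans to C20 across the oxolane | CC(=O)OCC(=C)C[C@@H]2O[C@@H]3[C@H]4[C@@H](CC[C@@](C)(O)[C@H]42)[C@@H](C)C(=O)O[C@@]3(C)C=C | intermediate
27 | allylic alcohol | OCC(=C)C[C@@H]2O[C@@H]3[C@H]4[C@@H](CC[C@@](C)(O)[C@H]42)[C@@H](C)C(=O)O[C@@]3(C)C=C | intermediate
28 | enal | O=CC(=C)C[C@@H]2O[C@@H]3[C@H]4[C@@H](CC[C@@](C)(O)[C@H]42)[C@@H](C)C(=O)O[C@@]3(C)C=C | intermediate
29 | oxime (E), the cycloaddition precursor | O/N=C/C(=C)C[C@@H]2O[C@@H]3[C@H]4[C@@H](CC[C@@](C)(O)[C@H]42)[C@@H](C)C(=O)O[C@@]3(C)C=C | intermediate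
30 | hydroximoyl chloride (not isolated) | ON=C(Cl)C(=C)C[C@@H]2O[C@@H]3[C@H]4[C@@H](CC[C@@](C)(O)[C@H]42)[C@@H](C)C(=O)O[C@@]3(C)C=C | intermediate
31 | nitrile oxide (not isolated) | [O-][N+]#CC(=C)C[C@@H]2O[C@@H]3[C@H]4[C@@H](CC[C@@](C)(O)[C@H]42)[C@@H](C)C(=O)O[C@@]3(C)C=C | intermediate
32 | pentacyclic isoxazoline: C34=N–O23–C22 with C33, oxonane closed | C=C1C[C@@H]2O[C@@H]3[C@H]4[C@@H](CC[C@@](C)(O)[C@H]42)[C@@H](C)C(=O)O[C@@]3(C)[C@H]5CC1=NO5 | intermediate
33 | β-hydroxy imine (not isolated) | C=C1C[C@@H]2O[C@@H]3[C@H]4[C@@H](CC[C@@](C)(O)[C@H]42)[C@@H](C)C(=O)O[C@@]3(C)[C@H](O)CC1=N | intermediate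
34 | β-hydroxy enone: C22 hydroxyl, C34 ketone | C=C1C[C@@H]2O[C@@H]3[C@H]4[C@@H](CC[C@@](C)(O)[C@H]42)[C@@H](C)C(=O)O[C@@]3(C)[C@H](O)CC1=O | intermediate
35 | octanoyl chloride | CCCCCCCC(=O)Cl | starting material
36 | C22 octanoate of 34 | C=C1C[C@@H]2O[C@@H]3[C@H]4[C@@H](CC[C@@](C)(O)[C@H]42)[C@@H](C)C(=O)O[C@@]3(C)[C@H](OC(=O)CCCCCCC)CC1=O | intermediate
37 | CNP0295349.4 (4S,6R,7S,8R,11R,14R,15R,20S,22R,34S in the locants used here) | C=C1C[C@@H]2O[C@@H]3[C@H]4[C@@H](CC[C@@](C)(O)[C@H]42)[C@@H](C)C(=O)O[C@@]3(C)[C@H](OC(=O)CCCCCCC)C[C@@H]1O | target

Total step count: 24. Longest linear sequence: 24 steps from 1 (2, 25 and 35 are bought).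

Steps least certain to work

Step 21 (key step). Two things may go wrong. Dimerisation of the nitrile oxide may outrun ring closure, because the arm and the vinyl group start from opposite faces of the oxolane and the ring is strained. The dipole may also be delivered to the wrong face of the vinyl group, since the tether may prefer C6 in the inside position over the lactone oxygen. The fallback closes the oxonane at C2–C34 by a Nozaki–Hiyama–Kishi reaction and sets C22 by reagent control. It sets out from methyl acetal 24. Ozonolysis of the vinyl group (O3, CH2Cl2–MeOH, −78 °C; Me2S) gives the C22 aldehyde F1. Allylboration with the enantiomer of B-allyldiisopinocampheylborane that delivers the 22R carbinol gives the homoallylic alcohol F2. Acylation with 35 and pyridine gives the octanoate F3. (2-Bromoallyl)trimethylsilane and BF3·OEt2 place a 2-bromoallyl arm on C4, by the same facial argument as in step 17, giving the vinyl bromide F4. Ozonolysis of the terminal alkene, which is more electron-rich than the bromoalkene, gives the C34 aldehyde F5. CrCl2 with catalytic NiCl2 in DMSO at high dilution then joins C2 to C34 and forms the allylic alcohol directly, so the fallback comes back to the route at 37, with C34 under substrate control.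

Step 1. Poor syn selectivity is the likely failure, since cyclic enolates are E-configured and closed transition states tend to the anti adduct. The fallback makes the same bond through an open transition state. It sets out from 1, which is converted (LDA, Me3SiCl) into the trimethylsilyl dienol ether F6. F6 is coupled with 2 under catalysis by tris(dimethylamino)sulfonium difluorotrimethylsilicate; such naked-enolate additions are syn-selective whatever the enolate geometry. The silylated adduct F7 is desilylated on mild acidic work-up, and the fallback comes back at 5.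

Step 14. The neutral, hindered tertiary hydroxyl may fail to attack the activated acid; prolonged heating with base may also cause epimerisation at C15 through ketene formation. The fallback turns the roles around and acylates the alkoxide. It sets out from acid 20, which is converted (C6F5OH, EDC, CH2Cl2) into the pentafluorophenyl ester F8. Deprotonation with NaN(SiMe3)2 in THF at −78 °C lets the tertiary alkoxide displace pentafluorophenoxide, and the fallback comes back at 22.

Step 24. The ring conformation may override the catalyst and give the wrong face, conjugate reduction of the α-methylene ketone may compete, and the octanoate may migrate to the new 1,3-syn hydroxyl. The fallback uses the C22 hydroxyl to direct the reduction and acylates afterwards. It sets out from 34. Narasaka–Prasad reduction (Et2BOMe, NaBH4, THF–MeOH, −78 °C) gives the syn-1,3-diol F9. The less hindered allylic hydroxyl is silylated (t-BuMe2SiCl, imidazole) to the C34 silyl ether F10. Acylation with 35, pyridine and DMAP gives the silylated octanoate F11. HF·pyridine removes the silyl group, and the fallback comes back at 37.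

Further compounds

F1 | step 21 | C22 aldehyde from ozonolysis of 24 | COC2O[C@@H]3[C@H]4[C@@H](CC[C@@](C)(O)[C@H]42)[C@@H](C)C(=O)O[C@@]3(C)C=O
F2 | step 21 | homoallylic alcohol, 22R | COC2O[C@@H]3[C@H]4[C@@H](CC[C@@](C)(O)[C@H]42)[C@@H](C)C(=O)O[C@@]3(C)[C@H](O)CC=C
F3 | step 21 | octanoate of F2 | COC2O[C@@H]3[C@H]4[C@@H](CC[C@@](C)(O)[C@H]42)[C@@H](C)C(=O)O[C@@]3(C)[C@H](OC(=O)CCCCCCC)CC=C
F4 | step 21 | vinyl bromide with 2-bromoallyl arm on C4 | C=C(Br)C[C@@H]2O[C@@H]3[C@H]4[C@@H](CC[C@@](C)(O)[C@H]42)[C@@H](C)C(=O)O[C@@]3(C)[C@H](OC(=O)CCCCCCC)CC=C
F5 | step 21 | C34 aldehyde | C=C(Br)C[C@@H]2O[C@@H]3[C@H]4[C@@H](CC[C@@](C)(O)[C@H]42)[C@@H](C)C(=O)O[C@@]3(C)[C@H](OC(=O)CCCCCCC)CC=O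
F6 | step 1 | trimethylsilyl dienol ether of 1 | C[Si](C)(C)OC1=C[C@@H](CC=C1C)C(C)=C
F7 | step 1 | trimethylsilyl ether of 5 | C[Si](C)(C)O[C@@H](C(C)=C)[C@H]1[C@@H](CC=C(C)C1=O)C(C)=C
F8 | step 14 | pentafluorophenyl ester of 20 | CC[Si](CC)(CC)O[C@@H]([C@@](C)(O)C=C)[C@H]1[C@@H](CC[C@@](C)(O)[C@H]1CO[Si](CC)(CC)CC)[C@@H](C)C(=O)Oc2c(F)c(F)c(F)c(F)c2F
F9 | step 24 | syn-1,3-diol (C22 and C34 hydroxyls) | C=C1C[C@@H]2O[C@@H]3[C@H]4[C@@H](CC[C@@](C)(O)[C@H]42)[C@@H](C)C(=O)O[C@@]3(C)[C@H](O)C[C@@H]1O
F10 | step 24 | C34 tert-butyldimethylsilyl ether of F9 | C=C1C[C@@H]2O[C@@H]3[C@H]4[C@@H](CC[C@@](C)(O)[C@H]42)[C@@H](C)C(=O)O[C@@]3(C)[C@H](O)C[C@@H]1O[Si](C)(C)C(C)(C)C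
F11 | step 24 | C22 octanoate of F10 | C=C1C[C@@H]2O[C@@H]3[C@H]4[C@@H](CC[C@@](C)(O)[C@H]42)[C@@H](C)C(=O)O[C@@]3(C)[C@H](OC(=O)CCCCCCC)C[C@@H]1O[Si](C)(C)C(C)(C)C
A1 | alternative 1 | cis-fused oxolane–cyclohexanone with C20 ketone and 2-bromoallyl arm | C=C(Br)C[C@@H]1O[C@@H](C(=O)[C@H](OCc3ccc(OC)cc3)CCO[Si](C)(C)C(C)(C)C)[C@H]2[C@H]([C@@H](C)CO[Si](C)(C)C(C)(C)C)CCC(=O)[C@H]21
A2 | alternative 1 | diazoketone (C6, C20 to C34) | [N-]=[N+]=CC(=O)[C@H](OCc1ccc(OC)cc1)CCO[Si](C)(C)C(C)(C)C
A3 | alternative 1 | 3-bromobut-3-enal | C=C(Br)CC=O
A4 | alternative 1 | 4-substituted cyclohex-2-enone | O=C1C=C[C@H]([C@@H](C)CO[Si](C)(C)C(C)(C)C)CC1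
A5 | alternative 2 | tricyclic lactone with C22 methyl ketone | C=C(CO[Si](C)(C)C(C)(C)C)C[C@@H]1O[C@@H]3[C@H]2[C@@H](CC[C@@](C)(O[Si](CC)(CC)CC)[C@H]21)[C@@H](C)C(=O)O[C@@]3(C)C(C)=O
A6 | alternative 2 | C6 acetate with the Z enol silane ester at C17 | C=C(CO[Si](C)(C)C(C)(C)C)C[C@@H]1OC(OC(C)=O)[C@H]2[C@@H](CC[C@@](C)(O[Si](CC)(CC)CC)[C@H]21)[C@@H](C)C(=O)O/C(C)=C(/C)O[Si](C)(C)C
A7 | alternative 3 | cis-fused oxolane–cyclohexanone with C11 tertiary alcohol | C=C(Br)C[C@@H]1O[C@@H]([C@@]3(C)OC(C)(C)O[C@@H]3CCO[Si](C)(C)C(C)(C)C)[C@H]2C(=O)CC[C@@](C)(O)[C@H]21
A8 | alternative 3 | 3-(4-oxopentanoyl)-2,5-dihydrofuran substrate | C=C(Br)C[C@@H]1O[C@@H]([C@@]3(C)OC(C)(C)O[C@@H]3CCO[Si](C)(C)C(C)(C)C)C(C(=O)CCC(C)=O)=C1
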